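**Retrosynthetic overview** (flavone numbering; C9 = oxepine CH2, C10 = O-bearing stereocentre, C11 = carbinol carbon)

- Feature: the oxepine ring (C2, C3, C9, C10, O, C2', C1') holds a C9H2–C10H–O unit that is a terminal epoxide in disguise. It sits between C3, the one ring C–H beside the C4 carbonyl that a lithium amide can remove, and C2', which is ortho to the electron-poor chromon-2-yl group and can carry fluorine.
- Key disconnection: C3–C9 (epoxide opening) and O–C2' (SNAr) in one operation, from 2'-fluoroflavone 10 and (R)-epoxide 14. C10 is bought in with 14 (hydrolytic kinetic resolution).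
- Flavone 10: pyranone ring by cyclodehydration of diketone 9, itself from the dianion of diprenyl acetophenone 4 and acid chloride 8.
- Ring order: rings A and B come from the starting materials, the pyranone ring is closed in step 6, the oxepine in step 10; then O-TIPS and three O-MOM groups are removed.

Key step: step 10

Assumption: the hydrolytic kinetic resolution follows its usual sense, the (S,S)-catalyst consuming the enantiomer that corresponds in space to (R)-propylene oxide; for 13 this leaves the (R)-epoxide, whose descriptor is R because C(CH3)2(OMOM) outranks the ring CH2. If the sense is the opposite one, the (R,R)-catalyst is used.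

**Route**

Step 1
Reactants: 1 2,4,6-trihydroxyacetophenone; 2 prenyl bromide
Product: 3 2,4,6-trihydroxy-3,5-bis(3-methylbut-2-enyl)acetophenone
Conditions: 2 (2.1 equiv), 10% aq. KOH, 0 °C → rt; chromatography
Reagents that add atoms: none
Why: C-prenylation of an acylphloroglucinol, in which the phenoxide reacts in water as a carbon nucleophile at its two free ring positions; mono- and over-alkylated material is separated.

Step 2
Reactants: 3 2,4,6-trihydroxy-3,5-bis(3-methylbut-2-enyl)acetophenone
Product: 4 2-hydroxy-4,6-bis(methoxymethoxy)-3,5-bis(3-methylbut-2-enyl)acetophenone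
Conditions: MOMCl (2.3 equiv), iPr2NEt, CH2Cl2, 0 °C → rt
Reagents that add atoms: chloromethyl methyl ether, COCCl
Why: O-alkylation to MOM acetals takes the 4-OH and one ortho-OH, while the other ortho-OH is held in a hydrogen bond to the acetyl carbonyl and stays free.

Step 3
Reactants: 5 2-fluoro-4-hydroxybenzoic acid
Product: 7 2-fluoro-4-(triisopropylsilyloxy)benzoic acid, via silyl ester 6 (not isolated)
Conditions: TIPSCl (2.2 equiv), imidazole, DMF, rt; then K2CO3, THF–MeOH–H2O, rt; 1 M HCl to pH 3
Reagents that add atoms: triisopropylsilyl chloride, CC(C)[Si](Cl)(C(C)C)C(C)C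
Why: Silylation of both acidic OH groups followed by selective hydrolysis of the silyl ester, which is far more labile than the hindered aryl silyl ether.

Step 4
Reactants: 7 2-fluoro-4-(triisopropylsilyloxy)benzoic acid
Product: 8 2-fluoro-4-(triisopropylsilyloxy)benzoyl chloride
Conditions: (COCl)2, cat. DMF, CH2Cl2, 0 °C → rt; evaporate, use crude
Reagents that add atoms: oxalyl chloride, O=C(Cl)C(=O)Cl
Why: Acid chloride formation through the Vilsmeier-type chloroiminium species; no water is present, so the aryl silyl ether is not touched.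

Step 5
Reactants: 4 2-hydroxy-4,6-bis(methoxymethoxy)-3,5-bis(3-methylbut-2-enyl)acetophenone; 8 2-fluoro-4-(triisopropylsilyloxy)benzoyl chloride
Product: 9 1-[2-fluoro-4-(triisopropylsilyloxy)phenyl]-3-[2-hydroxy-4,6-bis(methoxymethoxy)-3,5-bis(3-methylbut-2-enyl)phenyl]propane-1,3-dione
Conditions: LiHMDS (3.2 equiv), THF, −78 → −10 °C; 8, −78 °C → rt; aq. NH4Cl
Reagents that add atoms: none
Why: Excess LiHMDS forms the phenoxide–enolate dianion of 4, whose enolate carbon is acylated by 8 (direct C-acylation variant of the Baker–Venkataraman route to o-hydroxyaryl 1,3-diketones); any O-aroyl ester formed rearranges to the same diketone under the excess base.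

Step 6
Reactants: 9 the 1,3-diketone
Product: 10 2-[2-fluoro-4-(triisopropylsilyloxy)phenyl]-5,7-bis(methoxymethoxy)-6,8-bis(3-methylbut-2-enyl)chromen-4-one
Conditions: NaOAc, AcOH, 80 °C
Reagents that add atoms: none
Why: Cyclodehydration of an o-hydroxyaryl 1,3-diketone (last stage of the Baker–Venkataraman flavone synthesis): the free phenol adds to the B-ring-side carbonyl and the hemiketal loses water, and acetate-buffered acetic acid should be too weak to cleave MOM ethers or to add a phenol across a prenyl double bond.

Step 7
Reactants: 11 2-methylbut-3-en-2-ol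
Product: 12 3-(methoxymethoxy)-3-methylbut-1-ene
Conditions: MOMCl, iPr2NEt, CH2Cl2, 0 → 40 °C; distil
Reagents that add atoms: chloromethyl methyl ether, COCCl
Why: MOM protection of a tertiary alcohol before the epoxide exists, so that MOMCl and chloride never meet an oxirane and no Payne rearrangement or acetal migration is possible later.

Step 8
Reactants: 12 3-(methoxymethoxy)-3-methylbut-1-ene
Product: 13 rac-2-[2-(methoxymethoxy)propan-2-yl]oxirane
Conditions: mCPBA, NaHCO3, CH2Cl2, rt (slow, monosubstituted alkene)
Reagents that add atoms: 3-chloroperbenzoic acid, O=C(OO)c1cccc(Cl)c1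
Why: Prilezhaev epoxidation of the terminal alkene; the product is racemic and is resolved in the next step.

Step 9
Reactants: 13 rac-2-[2-(methoxymethoxy)propan-2-yl]oxirane
Product: 14 (R)-2-[2-(methoxymethoxy)propan-2-yl]oxirane
Conditions: (S,S)-(salen)Co(III)OAc (1–2 mol%), H2O (0.55 equiv), a little THF, 0 °C → rt; distil from the diol
Reagents that add atoms: none
Why: Jacobsen hydrolytic kinetic resolution: the chiral Co(III)–salen catalyst hydrates the (S)-epoxide at its CH2 much faster than the (R)-epoxide, so (R)-14 is left behind and the configuration of the later C10 is fixed by the catalyst.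

Step 10
Reactants: 10 the 2'-fluoroflavone; 14 (R)-2-[2-(methoxymethoxy)propan-2-yl]oxirane
Product: 17 oxepine-fused flavone with (R)-C10 carrying 5-OMOM 7-OMOM tertiary OMOM 4'-OTIPS, via 3-lithioflavone 15 (not isolated), via open-chain secondary alcohol 16 (not isolated)
Conditions: LDA (1.2 equiv), THF, −78 °C; 14 (1.5 equiv) then BF3·OEt2 (3 equiv), −78 °C; cold aq. NaHCO3 wash, crude 16 dried; NaHMDS (1.3 equiv), THF, 0 → 45 °C
Reagents that add atoms: none
Why: Proposed new method: LDA removes H3 of 10, the ring C–H beside the C4 carbonyl, and the vinyllithium 15 opens the BF3-activated epoxide at its unhindered CH2 by SN2 attack, which forms C3–C9 and leaves the C10–O bond and its (R) configuration untouched; the closest known reactions are C3 lithiation–trapping of flavones and BF3-assisted opening of terminal epoxides by vinyl- and aryllithiums. The oxygen leaves this opening bound to boron, which a later base would not release cleanly, so the boron is washed out with bicarbonate before NaHMDS turns crude 16 into its free alkoxide. The alkoxide adds to C2' and fluoride leaves (intramolecular SNAr by addition–elimination, the Meisenheimer charge running through C1' into C2=C3–C4=O), which closes the seven-membered oxepine through the O–C2' bond in a 7-exo-type attack on the arene carbon. No stereocentre is formed; C10 comes from 14. The step needs metallation at C3 and not at C3' (carbonyl direction at −78 °C and a bulky, non-coordinating TIPS ether beside C3'), attack at CH2 and not at CH of the epoxide (sterics), and O-arylation instead of addition of the alkoxide to C2 (that 5-endo addition is reversible, loss of fluoride is not). Sodium is chosen as counter-ion so that the fluoride ends as insoluble NaF and does not strip the silyl ether before ring closure.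

Step 11
Reactants: 17 the protected oxepine-fused flavone
Product: 18 4'-hydroxy compound: 17 without the TIPS group
Conditions: TBAF, AcOH, THF, 0 °C
Reagents that add atoms: none
Why: Fluoride cleaves the aryl silyl ether; acetic acid buffers the phenoxide, and the MOM acetals are inert to fluoride.

Step 12
Reactants: 18 the tris-MOM ether
Product: 19 target, (R)-oxepine-fused 5,7,4'-trihydroxy-6,8-diprenylflavone with the tertiary alcohol at C11
Conditions: HCl (about 1 M) in MeOH–THF, 40 °C; stop at full conversion
Reagents that add atoms: none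
Why: Acid-catalysed acetal exchange with methanol removes the two aryl MOM ethers and the tertiary alkyl MOM ether; mild acid and low temperature are chosen so that the freed phenols do not add to the prenyl groups and the tertiary alcohol does not ionise, and C10 bears no acidic or ionisable bond.

**Compound list**

1 | 2,4,6-trihydroxyacetophenone | CC(=O)c1c(O)cc(O)cc1O | starting material
2 | prenyl bromide | CC(C)=CCBr | starting material
3 | 2,4,6-trihydroxy-3,5-bis(3-methylbut-2-enyl)acetophenone | CC(=O)c1c(O)c(CC=C(C)C)c(O)c(CC=C(C)C)c1O | intermediate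
4 | 2-hydroxy-4,6-bis(methoxymethoxy)-3,5-bis(3-methylbut-2-enyl)acetophenone | CC(=O)c1c(O)c(CC=C(C)C)c(OCOC)c(CC=C(C)C)c1OCOC | intermediate
5 | 2-fluoro-4-hydroxybenzoic acid | OC(=O)c1ccc(O)cc1F | starting material
6 | triisopropylsilyl 2-fluoro-4-(triisopropylsilyloxy)benzoate (formed in the flask) | CC(C)[Si](OC(=O)c1ccc(O[Si](C(C)C)(C(C)C)C(C)C)cc1F)(C(C)C)C(C)C | intermediate
7 | 2-fluoro-4-(triisopropylsilyloxy)benzoic acid | OC(=O)c1ccc(O[Si](C(C)C)(C(C)C)C(C)C)cc1F | intermediate
8 | 2-fluoro-4-(triisopropylsilyloxy)benzoyl chloride | ClC(=O)c1ccc(O[Si](C(C)C)(C(C)C)C(C)C)cc1F | intermediate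
9 | 1-[2-fluoro-4-(triisopropylsilyloxy)phenyl]-3-[2-hydroxy-4,6-bis(methoxymethoxy)-3,5-bis(3-methylbut-2-enyl)phenyl]propane-1,3-dione | CC(C)=CCc1c(O)c(C(=O)CC(=O)c2ccc(O[Si](C(C)C)(C(C)C)C(C)C)cc2F)c(OCOC)c(CC=C(C)C)c1OCOC | intermediate
10 | 2-[2-fluoro-4-(triisopropylsilyloxy)phenyl]-5,7-bis(methoxymethoxy)-6,8-bis(3-methylbut-2-enyl)chromen-4-one | CC(C)=CCc1c(OCOC)c(CC=C(C)C)c2oc(cc(=O)c2c1OCOC)-c1ccc(O[Si](C(C)C)(C(C)C)C(C)C)cc1F | intermediate
11 | 2-methylbut-3-en-2-ol | CC(C)(O)C=C | starting material
12 | 3-(methoxymethoxy)-3-methylbut-1-ene | COCOC(C)(C)C=C | intermediate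
13 | rac-2-[2-(methoxymethoxy)propan-2-yl]oxirane | COCOC(C)(C)C1CO1 | intermediate
14 | (R)-2-[2-(methoxymethoxy)propan-2-yl]oxirane | C1[C@H](C(C)(C)OCOC)O1 | intermediate
15 | 3-lithio derivative of flavone 10 (formed in the flask) | CC(C)=CCc1c(OCOC)c(CC=C(C)C)c2oc(-c3ccc(O[Si](C(C)C)(C(C)C)C(C)C)cc3F)c([Li])c(=O)c2c1OCOC | intermediate
16 | flavone 10 carrying at C3 the (2R)-2-hydroxy-3-(methoxymethoxy)-3-methylbutyl chain (crude, carried on) | CC(C)=CCc1c(OCOC)c(CC=C(C)C)c2oc(-c3ccc(O[Si](C(C)C)(C(C)C)C(C)C)cc3F)c(C[C@H](C(C)(C)OCOC)O)c(=O)c2c1OCOC | intermediate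
17 | oxepine-fused flavone, (R) at C10, with 5-OMOM, 7-OMOM, tertiary OMOM and 4'-OTIPS | CC(C)=CCc1c(OCOC)c(CC=C(C)C)c2oc3c(c(=O)c2c1OCOC)C[C@H](C(C)(C)OCOC)Oc1cc(O[Si](C(C)C)(C(C)C)C(C)C)ccc1-3 | intermediate
18 | oxepine-fused flavone, (R) at C10, with 5-OMOM, 7-OMOM, tertiary OMOM and free 4'-OH | CC(C)=CCc1c(OCOC)c(CC=C(C)C)c2oc3c(c(=O)c2c1OCOC)C[C@H](C(C)(C)OCOC)Oc1cc(O)ccc1-3 | intermediate
19 | CNP0328977.2, (R)-configured oxepine-fused 5,7,4'-trihydroxy-6,8-diprenylflavone with a 2-hydroxypropan-2-yl group at C10 | CC(C)=CCc1c(O)c(CC=C(C)C)c2oc3c(c(=O)c2c1O)C[C@H](C(C)(C)O)Oc1cc(O)ccc1-3 | target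

**Step count and risks**

Total steps: 12. Longest linear sequence: 7 steps (steps 1, 2, 5, 6, 10, 11, 12).

Steps most likely to fail:

1. Step 10 (proposed new method). The 3-lithio species may not form cleanly or may not survive: metallation at C3' beside fluorine, β-elimination of the ring oxygen (the pyranone opens to an alkynone phenoxide), or addition to the hindered epoxide too slow to compete. The fallback uses known reactions only and makes the C3–C9 bond before the pyranone ring exists. It sets out from acetophenone 4 with epoxide 14. The phenoxide–enolate dianion of 4 (LDA, THF) opens 14 at CH2 under LiClO4 promotion, a metal-salt-promoted addition of a ketone lithium enolate to an epoxide, to give γ-hydroxy ketone F1. TESCl and imidazole give the secondary silyl ether F2. LiHMDS and acid chloride 8 give the 2-substituted 1,3-diketone F3. NaOAc in AcOH, then PPTS in MeOH, close the pyranone and remove the TES group, which comes back to the route at 16. Compound 16 is then closed to 17 with NaHMDS as in the second stage of step 10.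

2. Step 6. Acid may remove a MOM group during cyclodehydration, most easily the one beside the carbonyl, and the freed phenol, or the still free 2-OH of 9, may add to a neighbouring prenyl double bond to form a chroman. The fallback closes the pyranone by conjugate addition and oxidises afterwards. It sets out from acid chloride 8, which LiAlH(OtBu)3 at −78 °C reduces to aldehyde F4. Condensation of F4 with acetophenone 4 under pyrrolidine in EtOH (aldol condensation and oxa-Michael closure) gives flavanone F5. Dehydrogenation of F5 with iodine in pyridine at 90 °C comes back to the route at flavone 10.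

3. Step 1. The degree and site of alkylation are hard to control: O-prenylation and a second alkylation at an already substituted ring carbon (dearomatisation) compete with the 3,5-di-C-prenyl product. The fallback is a Friedel–Crafts prenylation: 1 is treated with 2-methylbut-3-en-2-ol 11 and BF3·OEt2 in dioxane at rt, so that the ring carbons are attacked by the dimethylallyl cation instead of an alkyl halide. It sets out from 1 and comes back at 3 and makes no new compound (F0).

Further compounds
F1 | step 10 | (4R)-4-hydroxy-1-[2-hydroxy-4,6-bis(methoxymethoxy)-3,5-bis(3-methylbut-2-enyl)phenyl]-5-(methoxymethoxy)-5-methylhexan-1-one | O=C(CC[C@H](C(C)(C)OCOC)O)c1c(O)c(CC=C(C)C)c(OCOC)c(CC=C(C)C)c1OCOC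
F2 | step 10 | triethylsilyl ether of F1 at the secondary hydroxyl | O=C(CC[C@H](C(C)(C)OCOC)O[Si](CC)(CC)CC)c1c(O)c(CC=C(C)C)c(OCOC)c(CC=C(C)C)c1OCOC
F3 | step 10 | 1,3-diketone from F2 and 8, carrying the (2R)-3-(methoxymethoxy)-3-methyl-2-(triethylsilyloxy)butyl chain on its central carbon | CC(C)=CCc1c(O)c(C(=O)C(C[C@H](C(C)(C)OCOC)O[Si](CC)(CC)CC)C(=O)c2ccc(O[Si](C(C)C)(C(C)C)C(C)C)cc2F)c(OCOC)c(CC=C(C)C)c1OCOC
F4 | step 6 | 2-fluoro-4-(triisopropylsilyloxy)benzaldehyde | O=Cc1ccc(O[Si](C(C)C)(C(C)C)C(C)C)cc1F
F5 | step 6 | 2-[2-fluoro-4-(triisopropylsilyloxy)phenyl]-5,7-bis(methoxymethoxy)-6,8-bis(3-methylbut-2-enyl)chroman-4-one | CC(C)=CCc1c(OCOC)c(CC=C(C)C)c2OC(CC(=O)c2c1OCOC)c1ccc(O[Si](C(C)C)(C(C)C)C(C)C)cc1F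
F0 | step 1 | none | none
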